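Readings and results are simulated from invented constants.

Take the fraction of the charge per hour as the unit for the solid's loss, and set out the flasks first.

| flask | solid substrate | remark | time |
|---|---|---|---|
| north-east | 0.91 mM | run made earlier |  |
| west | 8.6 mM | run made earlier |  |
| red | 1.2 mM |  | 15 h |
| ochre | 3.0 mM |  | 15 h |
| blue | 10 mM |  | 15 h |

1. [target] at the end for red, ochre, blue, in this order
2. how that number moves from the first to the last of them (falls all the way / hardly changes / rises all the way / falls, then rises / rises, then falls)

- percentages count the solid substrate that a species holds: one side product counts as two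
- solid, in amounts per volume of the solution: solid substrate
- the earlier runs were read with a standard deviation of 0.3 percentage points
- on the list of suspects stand: starting material -> intermediate A; starting material -> intermediate B; intermediate B <-> intermediate C; intermediate A -> target; intermediate B <-> intermediate D; intermediate D <-> intermediate C; target -> over-reaction product; solid substrate <-> starting material; starting material + intermediate B -> side product
- at the start none of the solid substrate is in solution
- "hardly changes" means that all values lie within two and a half points (for a concentration: within two and a half percent of the largest)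

- north-east (time / h: target / %, solid substrate / %): 0.667: 0, 87.6; 2.00: 3.6, 71.7; 4.00: 11.8, 56.1; 5.00: 17.7, 48.7; 8.00: 33.6, 27.3
- west (time / h: target / %, solid substrate / %): 0.667: 0.1, 98.6; 1.00: 0.2, 98.5; 2.00: 0.3, 97.3; 4.00: 1.5, 95.1; 8.00: 3.5, 92.0

(each reading ± 0.3 percentage points)

Read the solid column from 2.00 h to 8.00 h. North-east loses 0.0740 h⁻¹ of its charge per hour and west 0.00883 h⁻¹. That is a factor of 8.38 between them, against a factor of 9.45 in charge.

So multiply each fraction by its charge. North-east gives a feed of 0.0673 mM h⁻¹ and west 0.0760 mM h⁻¹, which makes the loss zero-order in the solid. Take the north-east value, since its drop of 44 percentage points stands further above the scatter of 0.3 points than the west drop of 5.3 points.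

Now read the target column at 8.00 h: the two runs hold 0.306 mM and 0.301 mM, so the target follows the same amount, not the same fraction.

Start from the 0.662 mM that north-east had lost by 8.00 h, and reckon the drain time, the hour at which a charge's solid fraction reaches zero at this feed. For red, 16.0 h exceeds the asked 15 h, and 5.59% of the charge remains. Expect the three flasks to stay level by my reckoning, which sets no value of its own.

The forecast gives 0.58 mM, 0.58 mM and 0.58 mM, so hardly changes, and says “All three runs should therefore match”.

The flasks give 0.581 mM, 0.581 mM and 0.581 mM, so hardly changes.

    starting material → intermediate A (k = 0.00450 min⁻¹)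
    starting material → intermediate B (k = 3.00 × 10⁻⁵ min⁻¹)
    intermediate B ⇌ intermediate C (K = 6.50, k = 2.60 × 10⁻⁴ min⁻¹)
    intermediate A → target (k = 0.0150 min⁻¹)
    intermediate B ⇌ intermediate D (K = 1.50, k = 0.00290 min⁻¹)
    intermediate D ⇌ intermediate C (k = 6.90 × 10⁻⁵ min⁻¹)
    target → over-reaction product (k = 8.50 × 10⁻⁴ min⁻¹)
    solid substrate ⇌ starting material, rate k8*(cs8 - [starting material]) while solid is left; crystals form when [starting material] > cs8 (solubility = 0.340 mM, k = 0.00960 min⁻¹)
    starting material + intermediate B → side product (k = 0.0360 M⁻¹ min⁻¹)

Red still holds 8.44% of its solid at 15.0 h. For ochre, the drain time comes to 42.7 h, which leaves 62.2% of the charge at 15 h, and the flask holds 63.4%. A far longer time parts the row, as the later state shows. At 150 h, red has 0% solid and 0.0930% target, or 0.00112 mM, while blue has 4.25% solid and 12.2% target, or 1.22 mM.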